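## Retrosynthetic overview

1. The target (13) ⇐ tris-TBS ether 12 ⇐ Heck coupling of aryl bromide 8 with 3,5-bis(TBSO)styrene 11, which makes the E-stilbene C–C bond.
2. The C2–CH2OH of 8 ⇐ truncation of the dioxolane side chain of 7 (acetonide cleavage, glycol cleavage, reduction); the controlling stereocentre is excised here.
3. The 1,4-benzodioxane ring of 7 (the only ring formed) ⇐ inverse-demand hetero-Diels–Alder of 4-bromo-o-benzoquinone (from 6) with E-styrene 5. The trans relationship comes from the E-alkene; the absolute configuration comes from the D-glyceraldehyde-derived allylic centre.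
4. 5 ⇐ cross-metathesis of silylated canolol 4 with vinyl dioxolane 2, made from D-glyceraldehyde acetonide 1.

Assumption: (R)-glyceraldehyde acetonide (freshly distilled, or freshly made from D-mannitol diacetonide) and canolol (4-vinylsyringol) are bought as catalogue items.

The route is a design from first principles and has not been run. The facial and regiochemical outcome of Step 4 is predicted by analogy (inside-alkoxy/Kishi model; known o-quinone + propenylarene cycloadditions), not demonstrated on this substrate.

## Route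

**Step 1**
Reactants: 1, (R)-2,2-dimethyl-1,3-dioxolane-4-carbaldehyde (2,3-O-isopropylidene-D-glyceraldehyde)
Product: 2, (S)-2,2-dimethyl-4-vinyl-1,3-dioxolane
Conditions: Ph3PCH3Br, n-BuLi, Et2O, −78 → 0 °C; careful distillation (volatile)
Reagents that add atoms: methyltriphenylphosphonium bromide, C[P+](c1ccccc1)(c1ccccc1)c1ccccc1.[Br-] (supplies CH2)
Why: Wittig methylenation of the aldehyde at low temperature leaves the α-stereocentre untouched; only its CIP label changes from R to S.

**Step 2**
Reactants: 3, canolol (2,6-dimethoxy-4-vinylphenol)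
Product: 4, tert-butyl(2,6-dimethoxy-4-vinylphenoxy)dimethylsilane
Conditions: TBSCl, imidazole, DMF, rt (trace BHT)
Reagents that add atoms: TBSCl, CC(C)(C)[Si](C)(C)Cl
Why: Imidazole-mediated O-silylation of the phenol gives an electron-releasing ether that prevents phenol oxidation in Step 4 and survives every step until the final fluoride treatment.

**Step 3**
Reactants: 4, tert-butyl(2,6-dimethoxy-4-vinylphenoxy)dimethylsilane; 2, (S)-2,2-dimethyl-4-vinyl-1,3-dioxolane (3 equiv)
Product: 5, tert-butyl{4-[(E)-2-[(4S)-2,2-dimethyl-1,3-dioxolan-4-yl]ethenyl]-2,6-dimethoxyphenoxy}dimethylsilane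
Conditions: Hoveyda–Grubbs II (5 mol %), CH2Cl2, 40 °C
Reagents that add atoms: none
Why: Olefin cross-metathesis of a styrene with an excess of a slowly homodimerising allylic ether gives the conjugated E-alkene under thermodynamic control, and the allylic stereocentre is not involved.

**Step 4**
Reactants: 5, the E-styrene above; 6, 4-bromocatechol (4-bromobenzene-1,2-diol, 2.5 equiv, slow addition)
Product: 7, (2S,3R)-6-bromo-3-[4-(tert-butyldimethylsilyloxy)-3,5-dimethoxyphenyl]-2-[(4R)-2,2-dimethyl-1,3-dioxolan-4-yl]-2,3-dihydro-1,4-benzodioxine. The ring is trans; C2 has the same spatial arrangement as (2R) in 8 and the target, and is labelled S only because the dioxolanyl group outranks C3. The major isomer is separated from minor facial and regio-isomers by chromatography.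
Conditions: Ag2O, 4 Å MS, PhMe, rt → 45 °C, dark
Reagents that add atoms: none (Ag2O only removes 2 H from 6 to give 4-bromo-o-benzoquinone in situ)
Why: Inverse-electron-demand hetero-Diels–Alder of the o-quinone (O=C–C=O as the 4π unit) with the electron-rich E-styrene is suprafacial, so the ring is trans. The quinone adds to the alkene face anti to the allylic C–O of the dioxolane (inside-alkoxy/Kishi model, expected dr about 3–6:1), which sets both ring centres from the glyceraldehyde stereocentre. The carbonyl oxygen para to Br is the more electrophilic one (Br donates into the other carbonyl) and bonds to the non-benzylic carbon, giving the 6-bromo regioisomer.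

**Step 5**
Reactants: 7, the bromo-benzodioxane acetonide above
Product: 8, [(2R,3R)-6-bromo-3-[4-(tert-butyldimethylsilyloxy)-3,5-dimethoxyphenyl]-2,3-dihydro-1,4-benzodioxin-2-yl]methanol
Conditions: H5IO6, EtOAc, rt; filter; then NaBH4, MeOH/THF, −10 → 0 °C
Reagents that add atoms: none (acetone and CH2O are lost; hydride only is added)
Why: Periodic acid hydrolyses the terminal acetonide and cleaves the released 1,2-diol (Malaprade) to the C2 aldehyde, which is reduced immediately by borohydride before the α-aryloxy aldehyde can epimerise or β-eliminate; neither ring stereocentre is touched.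

**Step 6**
Reactants: 9, 3,5-dihydroxybenzaldehyde
Product: 10, 3,5-bis(tert-butyldimethylsilyloxy)benzaldehyde
Conditions: TBSCl, imidazole, DMF, rt
Reagents that add atoms: TBSCl, CC(C)(C)[Si](C)(C)Cl
Why: Standard silylation of both phenols, so that one fluoride step later removes all three silyl groups.

**Step 7**
Reactants: 10, 3,5-bis(tert-butyldimethylsilyloxy)benzaldehyde
Product: 11, 3,5-bis(tert-butyldimethylsilyloxy)styrene
Conditions: Ph3PCH3Br, KHMDS, THF, −78 °C → rt
Reagents that add atoms: methyltriphenylphosphonium bromide, C[P+](c1ccccc1)(c1ccccc1)c1ccccc1.[Br-] (supplies CH2)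
Why: Wittig methylenation of a non-enolisable aryl aldehyde; aryl silyl ethers tolerate the salt-free ylide.

**Step 8**
Reactants: 8, the bromo alcohol above; 11, 3,5-bis(tert-butyldimethylsilyloxy)styrene (1.3 equiv)
Product: 12, [(2R,3R)-6-[(E)-2-[3,5-bis(tert-butyldimethylsilyloxy)phenyl]ethenyl]-3-[4-(tert-butyldimethylsilyloxy)-3,5-dimethoxyphenyl]-2,3-dihydro-1,4-benzodioxin-2-yl]methanol
Conditions: Pd2(dba)3 (2.5 mol %), [(t-Bu)3PH]BF4 (6 mol %), Cy2NMe, dioxane, 80 °C
Reagents that add atoms: none
Why: Mizoroki–Heck coupling: Pd/P(t-Bu)3 oxidatively adds the electron-rich aryl bromide, and syn-insertion/β-hydride elimination on the styrene gives the E-stilbene. The amine base leaves the aryl silyl ethers, the free alcohol and the remote stereocentres intact.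

**Step 9**
Reactants: 12, tris-TBS derivative of the target
Product: 13, 5-[(E)-2-[(2R,3R)-3-(4-hydroxy-3,5-dimethoxyphenyl)-2-(hydroxymethyl)-2,3-dihydro-1,4-benzodioxin-6-yl]ethenyl]benzene-1,3-diol
Conditions: TBAF, AcOH (1:1), THF, 0 °C → rt, degassed
Reagents that add atoms: none
Why: Fluoride cleaves the three aryl Si–O bonds; the AcOH buffer keeps the freed 4-hydroxybenzyl aryl ether from opening through a quinone methide, so C3 is not scrambled.

## Compound list

1 | (R)-2,2-dimethyl-1,3-dioxolane-4-carbaldehyde | O=C[C@H]1COC(C)(C)O1 | starting material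
2 | (S)-2,2-dimethyl-4-vinyl-1,3-dioxolane | C=C[C@H]1COC(C)(C)O1 | intermediate
3 | canolol (2,6-dimethoxy-4-vinylphenol) | C=Cc1cc(OC)c(O)c(OC)c1 | starting material
4 | tert-butyl(2,6-dimethoxy-4-vinylphenoxy)dimethylsilane | C=Cc1cc(OC)c(O[Si](C)(C)C(C)(C)C)c(OC)c1 | intermediate
5 | tert-butyl{4-[(E)-2-[(4S)-2,2-dimethyl-1,3-dioxolan-4-yl]ethenyl]-2,6-dimethoxyphenoxy}dimethylsilane | COc1cc(/C=C/[C@H]2COC(C)(C)O2)cc(OC)c1O[Si](C)(C)C(C)(C)C | intermediate
6 | 4-bromocatechol | Oc1ccc(Br)cc1O | starting material
7 | (2S,3R)-6-bromo-3-[4-(TBSO)-3,5-dimethoxyphenyl]-2-[(4R)-2,2-dimethyl-1,3-dioxolan-4-yl]-2,3-dihydro-1,4-benzodioxine | COc1cc([C@H]2Oc3cc(Br)ccc3O[C@@H]2[C@H]4COC(C)(C)O4)cc(OC)c1O[Si](C)(C)C(C)(C)C | intermediate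
8 | [(2R,3R)-6-bromo-3-[4-(TBSO)-3,5-dimethoxyphenyl]-2,3-dihydro-1,4-benzodioxin-2-yl]methanol | COc1cc([C@H]2Oc3cc(Br)ccc3O[C@@H]2CO)cc(OC)c1O[Si](C)(C)C(C)(C)C | intermediate
9 | 3,5-dihydroxybenzaldehyde | O=Cc1cc(O)cc(O)c1 | starting material
10 | 3,5-bis(tert-butyldimethylsilyloxy)benzaldehyde | O=Cc1cc(O[Si](C)(C)C(C)(C)C)cc(O[Si](C)(C)C(C)(C)C)c1 | intermediate
11 | 3,5-bis(tert-butyldimethylsilyloxy)styrene | C=Cc1cc(O[Si](C)(C)C(C)(C)C)cc(O[Si](C)(C)C(C)(C)C)c1 | intermediate
12 | tris-TBS derivative of the target | COc1cc([C@H]2Oc3cc(/C=C/c4cc(O[Si](C)(C)C(C)(C)C)cc(O[Si](C)(C)C(C)(C)C)c4)ccc3O[C@@H]2CO)cc(OC)c1O[Si](C)(C)C(C)(C)C | intermediate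
13 | 5-[(E)-2-[(2R,3R)-3-(4-hydroxy-3,5-dimethoxyphenyl)-2-(hydroxymethyl)-2,3-dihydro-1,4-benzodioxin-6-yl]ethenyl]benzene-1,3-diol | COc1cc([C@H]2Oc3cc(/C=C/c4cc(O)cc(O)c4)ccc3O[C@@H]2CO)cc(OC)c1O | target

## Step count and risks

Total steps: 9. Longest linear sequence: 6 (Steps 1, 3, 4, 5, 8, 9).

Steps most likely to fail:

1. **Step 4 (quinone cycloaddition).** The hindered β-substituted styrene may lose to quinone dimerisation or carbocyclic Diels–Alder modes, and both the Br-directed regioselectivity and the facial selectivity are only moderate predictions.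

2. **Step 5 (acetonide to CH2OH).** The intermediate α-aryloxy aldehyde can epimerise, or ring-open by β-elimination, which would erode ee; the aryl TBS ether may also be partly lost to the acid. Fallback: hydrolyse to the isolated diol, cleave under neutral conditions, and take the aldehyde straight to the configurationally robust carboxylic acid (Pinnick), then reduce the acid with BH3·THF.

3. **Step 8 (Heck on an electron-rich aryl bromide).** Oxidative addition may be slow, and regioisomeric or Z by-products or desilylation may occur. Fallback: switch to Suzuki–Miyaura coupling of 8 with the (E)-styryl pinacol boronate made from 11 by cross-metathesis with vinyl-Bpin.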